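Remark on the chemistry: atoms are numbered as in the eudesmane skeleton (ring A = C1–C5 and C10, ring B = C5–C10, C14 on C10, C15 on C4, C11–C13 on C7); the given SMILES is read as 3S,4S,5R,10R with a (Z)-2-methylbut-2-enoate (angelate) on O3.

## Analysis of the target

- The target is a trans-fused decalin. Ring A (C1–C5, C10) carries the angelate on C3 and a tertiary alcohol plus the C15 methyl on C4. Ring B (C5–C10) is a cyclohexenone (C6=C7–C8=O) whose C7 bears the 2-hydroperoxypropan-2-yl group (C11–C13). C10 is quaternary and bears C14.
- All four stereocentres (C3 S, C4 S, C5 R, C10 R) are contiguous on ring A. O3 and O4 are trans and both equatorial, H5 is axial and anti to C14, and the C15 and C14 methyl groups are syn-diaxial. The C4 configuration is therefore the strained one and will not come from equilibration.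
- Sensitive groups are the tertiary allylic hydroperoxide, the angelate (Z to E isomerisation, conjugate addition), the enone and the tertiary alcohol.
- The C8 carbonyl is 1,3 to the quaternary C10 and 1,4 (dissonant) to C5. Aldol or Robinson logic therefore cannot close ring B and needs a masked ring-B building block.
- The feature used here: O–C3–C4–O is the reduced form of a 1,2-diketone. The bonds C4–C5 and C9–C10, which flank the ring-fusion bond C5–C10, are the two bonds formed when an open-chain E alkene C5=C10 attacks a C4 carbonyl and the resulting C10 cation is captured by C9.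
- The hydroperoxide with the C6=C7 enone is the ene adduct of an isopropylidene ketone, so the C11–O bond and the C6=C7 double bond belong in the last step.

## Retrosynthetic reasoning

**24 to 23.** The two oxygen atoms on C11 are removed and the double bond returns from C6=C7 to C7=C11. The hydroperoxide is too labile to carry, and the isopropylidene ketone 23 is its ene precursor. The forward photo-oxygenation must abstract H6 rather than a methyl hydrogen and must spare the angelate.

**23 to 21 and 22.** The ester C–O bond at C3 is cut. Acid 22 isomerises easily, so it is attached late, to the only secondary hydroxyl of 21.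

**21 to 17 and 18, 17 to 16.** The C7=C11 bond is cut. Ketal 18 supplies C11–C13 as an electrophile and enol silane 17 fixes the nucleophilic site at C7. C9 is neopentyl, so ketone 16 enolises away from C10. Both hydroxyls are silylated in the same operation, so no separate protection is needed.

**16 to 15 to 14.** The C3–H bond is cut back to the α-ketol 15, because the C4 hydroxyl can deliver hydride to the α face of C3 and gives the trans diol. The C8 carbonyl of 15 is traced to the exocyclic methylene of 14, which is the scar left by an allylsilane terminator.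

**14 to 12 (key disconnection).** C4–C5 and C9–C10 are cut together. Both rings open and the three stereocentres C4, C5 and C10 are cleared. The precursor 12 is an achiral open-chain 2,3-dione with an E alkene and an allylsilane. The cut is placed here because C4 then becomes the acetyl carbonyl of a chelating 1,2-diketone. That is a substrate class for which a chiral Lewis acid can select one carbonyl face, and the chelate forces O4 equatorial and C15 axial. The forward reaction must close ring A, relay the cation from C10 into ring B, and fix the absolute configuration at C4.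

**12 to 9 and 10.** The C3–C4 bond is cut. The acetyl unit C4–C15 comes from the α-metallated enol ether of 10 as an acyl anion equivalent added to amide 9.

**9 to 6 and 7.** The C1–C2 bond is cut by a Claisen rearrangement. This also creates the C5=C10 alkene with E geometry from the allylic alcohol 6.

**6 to 4 and 5, 4 to 1 and 2.** The C5–C10 bond comes from addition of Grignard reagent 5 to aldehyde 4. The C6–C7 bond of 4 comes from a first Claisen rearrangement of the vinyl ether of alcohol 1 with 2.

## Alternatives that were turned down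

**Alternative 1: Robinson annulation (the textbook route).**
- Disconnection: C4=C5 and C1–C10 of ring A.
- Forward key step: asymmetric Michael addition of the mono-ketal ketone A1 (as a chiral enamine or imine) to the vinyl ketone A2, then aldol condensation to the bicyclic enone A3.
- Why turned down: the step builds only ring A on a purchased ring B and sets C10 alone. C3, C4 and C5 are left for later redox operations on a hindered tetrasubstituted enone. Because C5 and C8 are 1,4-related, C8 must be carried as a ketal and unmasked later. The step count would be about the same as the chosen route, but no step would address more than one stereocentre.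

**Alternative 2: dearomatization of a ring-A phenol.**
- Disconnection: C9–C10, by intramolecular para-alkylation of a phenol.
- Forward key step: metal-carbene (Buchner-type) attack of the α-diazoketone A4 on the arene, opening to the cross-conjugated dienone A5.
- Why turned down: the 1,2,3,4-tetrasubstituted arene needs about five steps. The carbene can attack either methyl-bearing carbon (C10 para or C4 ortho to the hydroxyl). A5 has ring A at the dienone level, so saturating C1–C2 and setting C3, C4 and C5 still take four operations. The enantioselective version is no better precedented than the step chosen.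

**Alternative 3: transannular cyclization of a ten-membered ring.**
- Disconnection: C5–C10 across a cyclodecadienone.
- Forward key step: protonation of the C1=C10 alkene of the commercial ketone A6, attack of C5 on C10 and loss of a proton from the C4 cation to give A7.
- Why turned down: A6 is achiral, so A7 is racemic unless a chiral proton source can discriminate its rapidly interconverting conformers. The positive charge moves from C10 to C4 and never functionalises C3, so the C3 oxygen would need a cis-dihydroxylation and an inversion. Termination gives alkene isomers. The route would also rest on a natural C15 ketone instead of building the skeleton.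

Key step: step 5

## Steps

Step 1
Reactants: 1 2-[(trimethylsilyl)methyl]prop-2-en-1-ol; 2 butyl vinyl ether
Product: 4 4-[(trimethylsilyl)methyl]pent-4-enal, via allyl vinyl ether 3 (not isolated)
Conditions: 2 (excess), Pd(OCOCF3)2 (1 mol %), 4,7-diphenyl-1,10-phenanthroline (1 mol %), Et3N (cat.), 75 °C; evaporate; xylene, 145 °C (sealed)
Reagents that add atoms: none
Why: Palladium-catalysed transfer vinylation gives the allyl vinyl ether, whose Claisen rearrangement forms the C6–C7 bond and gives the γ,δ-unsaturated aldehyde with the allylsilane intact.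

Step 2
Reactants: 4 4-[(trimethylsilyl)methyl]pent-4-enal; 5 isopropenylmagnesium bromide
Product: 6 rac-2-methyl-6-[(trimethylsilyl)methyl]hepta-1,6-dien-3-ol
Conditions: THF, −78 → 0 °C; aq. NH4Cl
Reagents that add atoms: none
Why: Grignard 1,2-addition forms the C5–C10 bond; the carbinol centre is racemic but is destroyed in step 3.

Step 3
Reactants: 6 rac-2-methyl-6-[(trimethylsilyl)methyl]hepta-1,6-dien-3-ol; 7 1,1-dimethoxy-N,N-dimethylethan-1-amine
Product: 9 (4E)-N,N,4-trimethyl-8-[(trimethylsilyl)methyl]nona-4,8-dienamide, via ketene N,O-acetal 8 (not isolated)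
Conditions: 7 (3 equiv), xylene, 140 °C, MeOH distilled off
Reagents that add atoms: none
Why: Eschenmoser–Claisen rearrangement forms the C1–C2 bond under neutral conditions that spare the allylsilane; the chair transition state with the chain equatorial should give the E trisubstituted C5=C10 alkene needed later for the trans ring fusion.

Step 4
Reactants: 9 (4E)-N,N,4-trimethyl-8-[(trimethylsilyl)methyl]nona-4,8-dienamide; 10 ethyl vinyl ether
Product: 12 (6E)-6-methyl-10-[(trimethylsilyl)methyl]undeca-6,10-diene-2,3-dione, via ethoxy enone 11 (not isolated)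
Conditions: 10, t-BuLi, THF, −78 → 0 °C; then 9, −78 → 0 °C; aq. NH4Cl; then oxalic acid dihydrate, wet SiO2, CH2Cl2, rt
Reagents that add atoms: water, O
Why: The α-lithiated enol ether (acyl anion equivalent) adds once to the tertiary amide, forming the C3–C4 bond; mild acid hydrolysis of the enol ether unveils the 2,3-dione without protodesilylation of the allylsilane.

Step 5
Reactants: 12 (6E)-6-methyl-10-[(trimethylsilyl)methyl]undeca-6,10-diene-2,3-dione
Product: 14 (1S,4aR,8aR)-1-hydroxy-1,4a-dimethyl-6-methylideneoctahydronaphthalen-2(1H)-one, via trimethylsilyl ether 13 (not isolated)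
Conditions: Cu(SbF6)2 (10 mol %), (S,S)-2,2′-(propane-2,2-diyl)bis(4-tert-butyl-4,5-dihydro-1,3-oxazole) (11 mol %), 4 Å molecular sieves, CH2Cl2 (0.005 M, slow addition of 12), −20 °C → rt; then citric acid, MeOH
Reagents that add atoms: none
Why: Proposed new method: the 2,3-dione binds the divalent copper centre as a five-membered chelate, the C5=C10 alkene adds through C5 to the acetyl carbonyl C4 (ring A, six-membered, 6-endo with respect to the alkene, tertiary cation at C10), the allylsilane adds through C9 to C10 (ring B, six-membered, 6-endo with respect to the allylsilane double bond, chair–chair and antiperiplanar to the new C4–C5 bond), and the β-silyl cation collapses by silyl transfer to the copper alkoxide, which releases 13 and turns the catalyst over. The closest known reaction types are bis(oxazoline)–copper-catalysed enantioselective aldol and carbonyl-ene additions to the acetyl carbonyl of chelated pyruvates and 2,3-diketones, and Lewis-acid cation–olefin bicyclizations terminated by allylsilanes; joining them in one cascade is new. C4 is controlled by the catalyst, which shields one face of the planar chelate; for this ligand attack on the si face of the acetyl carbonyl is expected, which corresponds to 4S, and the enantiomeric ligand is available if the sense is opposite. Because O4 must stay syn-periplanar to O3 in the chelate it ends equatorial and C15 axial, which is the 4α-hydroxy-4β-methyl arrangement. C5 and C10 are controlled by the E geometry of the alkene in the chair–chair transition state, which should give the trans fusion with H5 anti to C14. The step needs selection of the acetyl carbonyl over C3 (only C4–C5 closure gives a six-membered ring and a tertiary cation) and capture of the C10 cation by the allylsilane instead of proton loss; the equatorial O4 lies far from the C14 hydrogens and the allylsilane is a strong π-nucleophile, and high dilution suppresses intermolecular allylation.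

Step 6
Reactants: 14 (1S,4aR,8aR)-1-hydroxy-1,4a-dimethyl-6-methylideneoctahydronaphthalen-2(1H)-one
Product: 15 (1S,4aR,8aR)-1-hydroxy-1,4a-dimethylhexahydronaphthalene-2,6(1H,5H)-dione
Conditions: O3, CH2Cl2–MeOH, −78 °C; Me2S, −78 °C → rt
Reagents that add atoms: ozone, [O-][O+]=O
Why: Ozonolysis of the only C=C bond turns the exocyclic methylene left by the terminator into the C8 ketone.

Step 7
Reactants: 15 (1S,4aR,8aR)-1-hydroxy-1,4a-dimethylhexahydronaphthalene-2,6(1H,5H)-dione
Product: 16 (4aR,5S,6S,8aR)-5,6-dihydroxy-5,8a-dimethyloctahydronaphthalen-2(1H)-one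
Conditions: Me4NBH(OAc)3 (4 equiv), MeCN–AcOH (1:1), −30 °C
Reagents that add atoms: none
Why: Hydroxyl-directed triacetoxyborohydride reduction: the C4 hydroxyl binds boron and delivers hydride to the α face of C3, which should give the equatorial 3β (3S) alcohol trans to O4; the isolated C8 ketone is not reduced by this reagent.

Step 8
Reactants: 16 (4aR,5S,6S,8aR)-5,6-dihydroxy-5,8a-dimethyloctahydronaphthalen-2(1H)-one
Product: 17 (4aR,5S,6S,8aR)-5,8a-dimethyl-2,5,6-tris[(trimethylsilyl)oxy]-1,4,4a,5,6,7,8,8a-octahydronaphthalene
Conditions: Me3SiOTf (3.6 equiv), Et3N (5 equiv), CH2Cl2, 0 °C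
Reagents that add atoms: trimethylsilyl trifluoromethanesulfonate, C[Si](C)(C)OS(=O)(=O)C(F)(F)F
Why: Soft enolisation; the ketone enolises towards C7 because C9 is neopentyl, and both hydroxyls are silylated in the same pot.

Step 9
Reactants: 17 (4aR,5S,6S,8aR)-5,8a-dimethyl-2,5,6-tris[(trimethylsilyl)oxy]-1,4,4a,5,6,7,8,8a-octahydronaphthalene; 18 2,2-dimethoxypropane
Product: 21 (4aR,5S,6S,8aR)-5,6-dihydroxy-5,8a-dimethyl-3-(propan-2-ylidene)octahydronaphthalen-2(1H)-one, via methoxy ketone 19 (not isolated), via bis-silyl enone 20 (not isolated)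
Conditions: 18 (1.5 equiv), Me3SiOTf (10 mol %), CH2Cl2, −78 °C; DBU, rt; then citric acid, MeOH
Reagents that add atoms: none
Why: Mukaiyama-type aldol addition of the enol silane to the oxocarbenium ion from the ketal forms the C7–C11 bond; E1cB loss of methanol gives the conjugated isopropylidene ketone and methanolysis frees the diol.

Step 10
Reactants: 21 (4aR,5S,6S,8aR)-5,6-dihydroxy-5,8a-dimethyl-3-(propan-2-ylidene)octahydronaphthalen-2(1H)-one; 22 angelic acid
Product: 23 (1S,2S,4aR,8aR)-1-hydroxy-1,4a-dimethyl-6-oxo-7-(propan-2-ylidene)decahydronaphthalen-2-yl (2Z)-2-methylbut-2-enoate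
Conditions: 22 (3 equiv), 2,4,6-Cl3C6H2COCl, Et3N, toluene, rt; then 21, toluene, 80 °C
Reagents that add atoms: none
Why: Yamaguchi esterification through the mixed anhydride without a nucleophilic catalyst limits Z to E isomerisation; only the secondary C3 hydroxyl is acylated, the tertiary C4 hydroxyl is inert.

Step 11
Reactants: 23 (1S,2S,4aR,8aR)-1-hydroxy-1,4a-dimethyl-6-oxo-7-(propan-2-ylidene)decahydronaphthalen-2-yl (2Z)-2-methylbut-2-enoate
Product: 24 (1S,2S,4aR,8aR)-7-(2-hydroperoxypropan-2-yl)-1-hydroxy-1,4a-dimethyl-6-oxo-1,2,3,4,4a,5,6,8a-octahydronaphthalen-2-yl (2Z)-2-methylbut-2-enoate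
Conditions: O2, tetraphenylporphyrin (cat.), visible light, CH2Cl2, −20 °C
Reagents that add atoms: dioxygen, O=O
Why: Schenck ene reaction: singlet oxygen bonds to C11 and abstracts H6, the hydrogen on the substituent geminal to the carbonyl of the s-cis enone, so the new double bond C6=C7 is conjugated; no stereocentre is formed and the electron-poor angelate double bond should react much more slowly.

## Compound list

1 | 2-[(trimethylsilyl)methyl]prop-2-en-1-ol | C[Si](C)(C)CC(=C)CO | starting material
2 | butyl vinyl ether (1-(ethenyloxy)butane) | CCCCOC=C | starting material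
3 | trimethyl{2-[(ethenyloxy)methyl]prop-2-en-1-yl}silane | C[Si](C)(C)CC(=C)COC=C | intermediate
4 | 4-[(trimethylsilyl)methyl]pent-4-enal | C[Si](C)(C)CC(=C)CCC=O | intermediate
5 | isopropenylmagnesium bromide (prop-1-en-2-ylmagnesium bromide) | CC(=C)[Mg]Br | starting material
6 | rac-2-methyl-6-[(trimethylsilyl)methyl]hepta-1,6-dien-3-ol | CC(=C)C(O)CCC(=C)C[Si](C)(C)C | intermediate
7 | 1,1-dimethoxy-N,N-dimethylethan-1-amine | CC(OC)(OC)N(C)C | starting material
8 | N,N-dimethyl-1-({2-methyl-6-[(trimethylsilyl)methyl]hepta-1,6-dien-3-yl}oxy)ethen-1-amine | C=C(N(C)C)OC(CCC(=C)C[Si](C)(C)C)C(C)=C | intermediate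
9 | (4E)-N,N,4-trimethyl-8-[(trimethylsilyl)methyl]nona-4,8-dienamide | CN(C)C(=O)CC/C(C)=C/CCC(=C)C[Si](C)(C)C | intermediate
10 | ethyl vinyl ether (ethoxyethene) | CCOC=C | starting material
11 | (6E)-2-ethoxy-6-methyl-10-[(trimethylsilyl)methyl]undeca-1,6,10-trien-3-one | C=C(OCC)C(=O)CC/C(C)=C/CCC(=C)C[Si](C)(C)C | intermediate
12 | (6E)-6-methyl-10-[(trimethylsilyl)methyl]undeca-6,10-diene-2,3-dione | CC(=O)C(=O)CC/C(C)=C/CCC(=C)C[Si](C)(C)C | intermediate
13 | (1S,4aR,8aR)-1,4a-dimethyl-6-methylidene-1-[(trimethylsilyl)oxy]octahydronaphthalen-2(1H)-one | O=C1CC[C@]2(C)CC(=C)CC[C@H]2[C@]1(C)O[Si](C)(C)C | intermediate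
14 | (1S,4aR,8aR)-1-hydroxy-1,4a-dimethyl-6-methylideneoctahydronaphthalen-2(1H)-one | O=C1CC[C@]2(C)CC(=C)CC[C@H]2[C@]1(C)O | intermediate
15 | (1S,4aR,8aR)-1-hydroxy-1,4a-dimethylhexahydronaphthalene-2,6(1H,5H)-dione | O=C1CC[C@]2(C)CC(=O)CC[C@H]2[C@]1(C)O | intermediate
16 | (4aR,5S,6S,8aR)-5,6-dihydroxy-5,8a-dimethyloctahydronaphthalen-2(1H)-one | O[C@H]1CC[C@]2(C)CC(=O)CC[C@H]2[C@]1(C)O | intermediate
17 | (4aR,5S,6S,8aR)-5,8a-dimethyl-2,5,6-tris[(trimethylsilyl)oxy]-1,4,4a,5,6,7,8,8a-octahydronaphthalene | C[Si](C)(C)O[C@H]1CC[C@]2(C)CC(O[Si](C)(C)C)=CC[C@H]2[C@]1(C)O[Si](C)(C)C | intermediate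
18 | 2,2-dimethoxypropane | COC(C)(C)OC | starting material
19 | (4aR,5S,6S,8aR)-3-(2-methoxypropan-2-yl)-5,8a-dimethyl-5,6-bis[(trimethylsilyl)oxy]octahydronaphthalen-2(1H)-one (mixture at C3) | C[Si](C)(C)O[C@H]1CC[C@]2(C)CC(=O)C(C(C)(C)OC)C[C@H]2[C@]1(C)O[Si](C)(C)C | intermediate
20 | (4aR,5S,6S,8aR)-5,8a-dimethyl-3-(propan-2-ylidene)-5,6-bis[(trimethylsilyl)oxy]octahydronaphthalen-2(1H)-one | C[Si](C)(C)O[C@H]1CC[C@]2(C)CC(=O)C(=C(C)C)C[C@H]2[C@]1(C)O[Si](C)(C)C | intermediate
21 | (4aR,5S,6S,8aR)-5,6-dihydroxy-5,8a-dimethyl-3-(propan-2-ylidene)octahydronaphthalen-2(1H)-one | O[C@H]1CC[C@]2(C)CC(=O)C(=C(C)C)C[C@H]2[C@]1(C)O | intermediate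
22 | angelic acid, (2Z)-2-methylbut-2-enoic acid | C/C=C(/C)C(=O)O | starting material
23 | (1S,2S,4aR,8aR)-1-hydroxy-1,4a-dimethyl-6-oxo-7-(propan-2-ylidene)decahydronaphthalen-2-yl (2Z)-2-methylbut-2-enoate | C/C=C(/C)C(=O)O[C@H]1CC[C@]2(C)CC(=O)C(=C(C)C)C[C@H]2[C@]1(C)O | intermediate
24 | (1S,2S,4aR,8aR)-7-(2-hydroperoxypropan-2-yl)-1-hydroxy-1,4a-dimethyl-6-oxo-1,2,3,4,4a,5,6,8a-octahydronaphthalen-2-yl (2Z)-2-methylbut-2-enoate | C/C=C(/C)C(=O)O[C@H]1CC[C@]2(C)CC(=O)C(C(C)(C)OO)=C[C@H]2[C@]1(C)O | target

## Step count and least certain steps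

Total step count: 11. Longest linear sequence: 11 steps (from 1 to 24; the route is linear).

**Step 5 (key step).**
- What may go wrong: the cascade may stop after the first ring by proton loss from the C10 cation. The allylsilane may add to the activated diketone of a second molecule. Facial discrimination by the catalyst may be poor. Part of the material may react through a non-chelated or boat-like transition state, because the chair–chair path has to build the syn-diaxial C14/C15 methyl pair.
- Fallback (sets out from 12, comes back at 16): racemic synthesis followed by resolution, with established reaction classes. Stoichiometric SnCl4 in CH2Cl2 at −78 °C is the classical activation for allylsilane-terminated cation–olefin cyclization onto a Lewis-acid-bound carbonyl, and the more cationic intermediate favours complete bicyclization. It should give 14 together with its enantiomer, (1R,4aS,8aS)-1-hydroxy-1,4a-dimethyl-6-methylideneoctahydronaphthalen-2(1H)-one F1. Ozonolysis and directed reduction as in steps 6 and 7 carry the racemate through the enantiomeric dione F2 to 16 and its enantiomer, the (4aS,5R,6R,8aS)-diol F3. Acylation with Candida antarctica lipase B and vinyl acetate is expected to convert the 6R enantiomer into its acetate, (1R,2R,4aS,8aS)-1-hydroxy-1,4a-dimethyl-6-oxodecahydronaphthalen-2-yl acetate F4. Unreacted 16 is separated and enters step 8.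

**Step 9.**
- What may go wrong: the hindered tertiary oxocarbenium ion may add slowly to the enol silane, so that silyl transfer and protodesilylation back to the ketone compete. Elimination of methanol may be incomplete or may give the non-conjugated isopropenyl isomer.
- Fallback (sets out from 16, comes back at 21): enolate aldol chemistry on a protected diol. 16 is converted with 18 and catalytic TsOH into its acetonide, the 5,6-O-isopropylidene derivative F5. Deprotonation with LiN(iPr)2 at −78 °C (towards C7) and addition of acetone gives the β-hydroxy ketone F6. Mesylation (MsCl, Et3N) and elimination with DBU gives the acetonide of the isopropylidene ketone F7. Aqueous HCl in THF removes the acetonide and gives 21.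

**Step 10.**
- What may go wrong: acylation of the hindered C3 hydroxyl next to the quaternary C4 may be slow, and the longer heating then allows isomerisation of the angelate to the tiglate.
- Fallback (sets out from 21, comes back at 23): build the Z double bond on the substrate. 21 is esterified (DCC, DMAP) with 2-[bis(2,2,2-trifluoroethoxy)phosphoryl]propanoic acid to give the phosphonate ester F8. Still–Gennari olefination (KN(SiMe3)2, 18-crown-6, THF, −78 °C, acetaldehyde) should give the Z-2-methylbut-2-enoate 23.

**Step 11.**
- What may go wrong: hydrogen abstraction from a C12/C13 methyl instead of H6 (regioisomeric ene reaction), slow competing ene reaction at the angelate, or decomposition of the hydroperoxide on prolonged irradiation.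
- Fallback (sets out from 17, comes back at 24): install the C11 oxygen by an aldol reaction and exchange it for the hydroperoxide. Mukaiyama aldol addition of 17 to acetone (TiCl4, CH2Cl2, −78 °C; then citric acid, MeOH) gives the triol ketone F9. Yamaguchi acylation as in step 10 gives its 3-angelate F10. Dehydrogenation with 2-iodoxybenzoic acid in DMSO (only the C6–C7 position can be desaturated) gives the tertiary allylic alcohol F11. Acid-catalysed substitution with concentrated aqueous H2O2 (catalytic H2SO4, Et2O, 0 °C) at the tertiary allylic C11 gives 24.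

## Further compounds

F1 | step 5 | (1R,4aS,8aS)-1-hydroxy-1,4a-dimethyl-6-methylideneoctahydronaphthalen-2(1H)-one | O=C1CC[C@@]2(C)CC(=C)CC[C@@H]2[C@@]1(C)O
F2 | step 5 | (1R,4aS,8aS)-1-hydroxy-1,4a-dimethylhexahydronaphthalene-2,6(1H,5H)-dione | O=C1CC[C@@]2(C)CC(=O)CC[C@@H]2[C@@]1(C)O
F3 | step 5 | (4aS,5R,6R,8aS)-5,6-dihydroxy-5,8a-dimethyloctahydronaphthalen-2(1H)-one | O[C@@H]1CC[C@@]2(C)CC(=O)CC[C@@H]2[C@@]1(C)O
F4 | step 5 | (1R,2R,4aS,8aS)-1-hydroxy-1,4a-dimethyl-6-oxodecahydronaphthalen-2-yl acetate | CC(=O)O[C@@H]1CC[C@@]2(C)CC(=O)CC[C@@H]2[C@@]1(C)O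
F5 | step 9 | 5,6-O-isopropylidene derivative (acetonide) of 16 | CC1(C)O[C@H]2CC[C@]3(C)CC(=O)CC[C@H]3[C@]2(C)O1
F6 | step 9 | 3-(2-hydroxypropan-2-yl) derivative of the acetonide of 16 (mixture at C3) | CC1(C)O[C@H]2CC[C@]3(C)CC(=O)C(C(C)(C)O)C[C@H]3[C@]2(C)O1
F7 | step 9 | 5,6-O-isopropylidene derivative (acetonide) of 21 | CC1(C)O[C@H]2CC[C@]3(C)CC(=O)C(=C(C)C)C[C@H]3[C@]2(C)O1
F8 | step 10 | (1S,2S,4aR,8aR)-1-hydroxy-1,4a-dimethyl-6-oxo-7-(propan-2-ylidene)decahydronaphthalen-2-yl 2-[bis(2,2,2-trifluoroethoxy)phosphoryl]propanoate | CC(C(=O)O[C@H]1CC[C@]2(C)CC(=O)C(=C(C)C)C[C@H]2[C@]1(C)O)P(=O)(OCC(F)(F)F)OCC(F)(F)F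
F9 | step 11 | (4aR,5S,6S,8aR)-5,6-dihydroxy-3-(2-hydroxypropan-2-yl)-5,8a-dimethyloctahydronaphthalen-2(1H)-one (mixture at C3) | O[C@H]1CC[C@]2(C)CC(=O)C(C(C)(C)O)C[C@H]2[C@]1(C)O
F10 | step 11 | (1S,2S,4aR,8aR)-1-hydroxy-7-(2-hydroxypropan-2-yl)-1,4a-dimethyl-6-oxodecahydronaphthalen-2-yl (2Z)-2-methylbut-2-enoate (mixture at C7) | C/C=C(/C)C(=O)O[C@H]1CC[C@]2(C)CC(=O)C(C(C)(C)O)C[C@H]2[C@]1(C)O
F11 | step 11 | (1S,2S,4aR,8aR)-1-hydroxy-7-(2-hydroxypropan-2-yl)-1,4a-dimethyl-6-oxo-1,2,3,4,4a,5,6,8a-octahydronaphthalen-2-yl (2Z)-2-methylbut-2-enoate | C/C=C(/C)C(=O)O[C@H]1CC[C@]2(C)CC(=O)C(C(C)(C)O)=C[C@H]2[C@]1(C)O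
A1 | alternative 1 | 7-methyl-1,4-dioxaspiro[4.5]decan-8-one (racemic) | CC1CC2(CCC1=O)OCCO2
A2 | alternative 1 | pent-1-en-3-one | CCC(=O)C=C
A3 | alternative 1 | (4a′R)-1′,4a′-dimethyl-3′,4′,4a′,5′,7′,8′-hexahydro-2′H-spiro[1,3-dioxolane-2,6′-naphthalen]-2′-one | O=C1CC[C@]2(C)CC3(OCCO3)CCC2=C1C
A4 | alternative 2 | 1-diazo-4-(3-hydroxy-2,6-dimethylphenyl)butan-2-one | Cc1ccc(O)c(C)c1CCC(=O)C=[N+]=[N-]
A5 | alternative 2 | (4aS)-1,4a-dimethyl-4a,5,7,8-tetrahydronaphthalene-2,6-dione | O=C1C=C[C@]2(C)CC(=O)CCC2=C1C
A6 | alternative 3 | (3E,7E)-3,7-dimethyl-10-(propan-2-ylidene)cyclodeca-3,7-dien-1-one | O=C1C/C(C)=C/CC/C(C)=C/CC1=C(C)C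
A7 | alternative 3 | rel-(4aR,8aR)-5,8a-dimethyl-3-(propan-2-ylidene)-3,4,4a,7,8,8a-hexahydronaphthalen-2(1H)-one (racemic, one enantiomer drawn) | CC1=CCC[C@]2(C)CC(=O)C(=C(C)C)C[C@@H]12
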